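## Retrosynthetic overview

1. Sideroxylonal A ⇒ take the two formyl groups off ring B (returned last by Vilsmeier–Haack formylation) and mask its three phenols as benzyl ethers; ring A keeps its formyl groups throughout.
2. Pyran ring ⇒ cut O1–C2 and C4a–C4 together: a formal [3+3] union of a 1,3-C,O-dinucleophile (O1–C8a–C4a of 2,4-diformylphloroglucinol) with a 1,3-dielectrophile (a C2–C3–C4 allyl cation).
3. Enabling feature: C2 is benzylic to the 2,4,6-trioxygenated ring B, so C2–C3–C4 forms a stabilised allyl cation from an allylic alcohol; C4a is the single unsubstituted carbon of the mirror-symmetric ring A and lies between the two equivalent hydroxyl-bearing carbons C5 and C8a, so either oxygen closes the same ring.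
4. Allylic alcohol ⇒ 2,4,6-tris(benzyloxy)phenyllithium + 2-isopropyl-5-methylhex-2-enal, the commercial self-aldol dimer of isovaleraldehyde, which already holds C2, C3, C4, the isopropyl and the isobutyl group.
5. Ring order: rings A and B are bought as phloroglucinol derivatives; the pyran ring is the only ring made (step 3), and C2, C3 and C4 are set in that step.

Key step: step 3

Assumption: the commercial enal is taken as its (E)-isomer (its geometry is lost on ionisation in step 3), and TRIP, 3,3'-bis(2,4,6-triisopropylphenyl)-1,1'-binaphthyl-2,2'-diyl hydrogen phosphate, is written for step 3 on the understanding that the enantiomer with the required sense of induction at C4 is used.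

## Route

Step 1
Reactants: 1 phloroglucinol
Product: 3 2,4-diformylphloroglucinol (2,4,6-trihydroxybenzene-1,3-dicarbaldehyde), via bis(iminium) dichloride 2 (not isolated)
Conditions: POCl3 (2.2 equiv), DMF (2.2 equiv), 1,4-dioxane, 0 °C → rt; then H2O, 50 °C
Reagents that add atoms: N,N-dimethylformamide (DMF), CN(C)C=O; water, O
Why: Vilsmeier–Haack formylation, in which the chloroiminium ion should attack the strongly activated triphenol ring twice and hydrolysis of bis(iminium) salt 2 should give the dialdehyde; no stereocentre is formed.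

Step 2
Reactants: 4 1,3,5-tris(benzyloxy)benzene; 5 (E)-2-isopropyl-5-methylhex-2-enal
Product: 8 (E)-2-isopropyl-5-methyl-1-[2,4,6-tris(benzyloxy)phenyl]hex-2-en-1-ol (racemic), via 2,4,6-tris(benzyloxy)phenyllithium 6 (not isolated), via lithium alkoxide 7 (not isolated)
Conditions: n-BuLi (1.1 equiv), THF, 0 °C, 1 h; then 5, −78 → 0 °C; sat. aq. NH4Cl; chromatography on Et3N-deactivated SiO2
Reagents that add atoms: none
Why: Directed ortho-lithiation between two alkoxy groups followed by 1,2-addition of the aryllithium to the enal carbonyl should give the carbinol, whose new centre is formed racemic without consequence because it is ionised in step 3.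

Step 3
Reactants: 8 (E)-2-isopropyl-5-methyl-1-[2,4,6-tris(benzyloxy)phenyl]hex-2-en-1-ol; 3 2,4-diformylphloroglucinol (1.5 equiv)
Product: 11 (2R,3R,4S)-5,7-dihydroxy-4-isobutyl-3-isopropyl-2-[2,4,6-tris(benzyloxy)phenyl]chroman-6,8-dicarbaldehyde, via allyl cation 9 (not isolated), via Friedel–Crafts adduct 10 (not isolated)
Conditions: TRIP (10 mol %, the enantiomer that gives (4S)-11), 5 Å MS, CHCl3, −30 → 0 °C, 8 added slowly
Reagents that add atoms: none
Why: Proposed new method: the chiral phosphoric acid ionises racemic 8 to allyl cation 9, held as a contact ion pair with the chiral phosphate and with its aryl group cis to C4 because the 2-isopropyl group blocks the other position; the one unsubstituted ring carbon of 3 then attacks the alkyl terminus C4 (Friedel–Crafts) to give (Z)-styrene 10, and acid-mediated addition of the flanking phenol O–H across C2=C3 closes the ring; the closest known reaction types are the Brønsted acid-catalysed annulation of phenols with allylic alcohols to chromans and chiral phosphoric acid-catalysed substitutions of allylic alcohols through allyl cation–phosphate ion pairs, which have not been joined into one enantioselective intermolecular annulation on a phloroglucinol. The pyran ring closes 6-endo-trig on the styrene (Markovnikov hydroalkoxylation, O1 to C2), the developing C2 cation being stabilised by the 2,4,6-tris(benzyloxy)phenyl ring. C4 is set by the catalyst, whose phosphate hydrogen-bonds to a phenol of 3 and guides the nucleophilic carbon to one enantiotopic face of the cation terminus. C3 and C2 are set by the substrate: anti addition of O and H across the (Z)-alkene through a chair transition state with aryl and isopropyl trans-diaxial, in which the isobutyl group takes the pseudo-equatorial site to avoid a 1,3-diaxial clash with the aryl group, should give the 2,3-trans,3,4-cis chroman, whose ring flip places aryl and isopropyl equatorial. The step needs attack at C4 and not at C2 (C2 is shielded by two ortho benzyloxy groups and the isopropyl group, and attack there or on oxygen is reversible by re-ionisation), six- over five-membered closure (benzylic against tertiary alkyl cation) and no choice between ring oxygens, which the mirror symmetry of 3 secures because its nucleophilic carbon lies between two equivalent hydroxyl groups.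

Step 4
Reactants: 11 (2R,3R,4S)-5,7-dihydroxy-4-isobutyl-3-isopropyl-2-[2,4,6-tris(benzyloxy)phenyl]chroman-6,8-dicarbaldehyde
Product: 12 (2R,3R,4S)-5,7-dihydroxy-4-isobutyl-3-isopropyl-2-(2,4,6-trihydroxyphenyl)chroman-6,8-dicarbaldehyde
Conditions: H2 (1 atm), Pd/C (10 wt %), EtOAc, rt, stopped at full debenzylation; used at once
Reagents that add atoms: none
Why: Catalytic hydrogenolysis of aryl benzyl ethers under neutral conditions should be much faster than reduction of the hydrogen-bonded aryl aldehydes or cleavage of the hindered C2–O1 bond, and it touches no stereocentre.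

Step 5
Reactants: 12 (2R,3R,4S)-5,7-dihydroxy-4-isobutyl-3-isopropyl-2-(2,4,6-trihydroxyphenyl)chroman-6,8-dicarbaldehyde
Product: 14 sideroxylonal A, via bis(iminium) dichloride 13 (not isolated)
Conditions: POCl3 (2.5 equiv), DMF (3 equiv), EtOAc, 0 °C; then H2O, 0 °C → rt
Reagents that add atoms: N,N-dimethylformamide (DMF), CN(C)C=O; water, O
Why: Vilsmeier–Haack formylation of the free phloroglucinol ring B at its only two unsubstituted positions (ring A has none), as in step 1, run cold so that the C2–O1 bond is not ionised and the three stereocentres are kept.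

## Compound list

1 | phloroglucinol (benzene-1,3,5-triol) | Oc1cc(O)cc(O)c1 | starting material
2 | bis(iminium) dichloride of phloroglucinol (2,4-bis(dimethyliminiomethyl)phloroglucinol dichloride) | C[N+](C)=Cc1c(O)cc(O)c(C=[N+](C)C)c1O.[Cl-].[Cl-] | intermediate
3 | 2,4-diformylphloroglucinol (2,4,6-trihydroxybenzene-1,3-dicarbaldehyde) | O=Cc1c(O)cc(O)c(C=O)c1O | intermediate
4 | 1,3,5-tris(benzyloxy)benzene | C(Oc1cc(OCc2ccccc2)cc(OCc2ccccc2)c1)c1ccccc1 | starting material
5 | (E)-2-isopropyl-5-methylhex-2-enal | CC(C)C/C=C(\C(C)C)C=O | starting material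
6 | 2,4,6-tris(benzyloxy)phenyllithium | [Li]c1c(OCc2ccccc2)cc(OCc2ccccc2)cc1OCc1ccccc1 | intermediate
7 | lithium (E)-2-isopropyl-5-methyl-1-[2,4,6-tris(benzyloxy)phenyl]hex-2-en-1-olate (racemic) | [Li]OC(c1c(OCc2ccccc2)cc(OCc2ccccc2)cc1OCc1ccccc1)/C(=C/CC(C)C)C(C)C | intermediate
8 | (E)-2-isopropyl-5-methyl-1-[2,4,6-tris(benzyloxy)phenyl]hex-2-en-1-ol (racemic at C1) | OC(c1c(OCc2ccccc2)cc(OCc2ccccc2)cc1OCc1ccccc1)/C(=C/CC(C)C)C(C)C | intermediate
9 | 2-isopropyl-5-methyl-1-[2,4,6-tris(benzyloxy)phenyl]hex-2-en-1-ylium (allyl cation, paired with the chiral phosphate) | CC(C)C/C=C(\C(C)C)[CH+]c1c(OCc2ccccc2)cc(OCc2ccccc2)cc1OCc1ccccc1 | intermediate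
10 | 2,4,6-trihydroxy-5-{(1Z)-2-isopropyl-5-methyl-1-[2,4,6-tris(benzyloxy)phenyl]hex-1-en-3-yl}benzene-1,3-dicarbaldehyde, chain C3 configured as C4 of 11 | CC(C)C[C@H](c1c(O)c(C=O)c(O)c(C=O)c1O)/C(=C\c1c(OCc2ccccc2)cc(OCc2ccccc2)cc1OCc1ccccc1)C(C)C | intermediate
11 | (2R,3R,4S)-5,7-dihydroxy-4-isobutyl-3-isopropyl-2-[2,4,6-tris(benzyloxy)phenyl]chroman-6,8-dicarbaldehyde | CC(C)C[C@@H]1c2c(O)c(C=O)c(O)c(C=O)c2O[C@@H](c2c(OCc3ccccc3)cc(OCc3ccccc3)cc2OCc2ccccc2)[C@@H]1C(C)C | intermediate
12 | (2R,3R,4S)-5,7-dihydroxy-4-isobutyl-3-isopropyl-2-(2,4,6-trihydroxyphenyl)chroman-6,8-dicarbaldehyde | CC(C)C[C@@H]1c2c(O)c(C=O)c(O)c(C=O)c2O[C@@H](c2c(O)cc(O)cc2O)[C@@H]1C(C)C | intermediate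
13 | bis(iminium) dichloride of 12 (dimethyliminiomethyl groups at both free positions of ring B) | CC(C)C[C@@H]1c2c(O)c(C=O)c(O)c(C=O)c2O[C@@H](c2c(O)c(C=[N+](C)C)c(O)c(C=[N+](C)C)c2O)[C@@H]1C(C)C.[Cl-].[Cl-] | intermediate
14 | sideroxylonal A, (2R,3R,4S)-2-(3,5-diformyl-2,4,6-trihydroxyphenyl)-5,7-dihydroxy-4-isobutyl-3-isopropylchroman-6,8-dicarbaldehyde (2,3-trans, 3,4-cis) | CC(C)C[C@@H]1c2c(O)c(C=O)c(O)c(C=O)c2O[C@@H](c2c(O)c(C=O)c(O)c(C=O)c2O)[C@@H]1C(C)C | target

## Step count and risks

Total step count: 5. Longest linear sequence: 4 steps (4 → 8 → 11 → 12 → 14; the branch 1 → 3 joins at step 3).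

Steps most likely to fail:

1. Step 3 (proposed new method). The process at risk is weak enantiofacial discrimination at the C4 terminus of the cation, for example through uncatalysed ionisation of 8 by the acidic phenol 3. A second risk is loss of the kinetic 3,4-cis relationship if the C2–O1 bond reopens and the C3 proton is lost and returned; the C3 epimer may be of similar stability, so the reaction should be stopped once cyclisation is complete. The fallback uses known chemistry and sets out from 8 and 3. The annulation is run with an achiral Brønsted acid (diphenyl phosphate, CH2Cl2, 0 °C), the established acid-catalysed phenol/allylic alcohol chroman synthesis. It should give 11 as the racemate, that is together with its mirror image ent-11 F1. Diastereomers are removed on silica, and the racemate is resolved by preparative HPLC on an amylose tris(3,5-dimethylphenylcarbamate) phase. F1 is discarded and the route is rejoined at 11.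

2. Step 5. The process at risk is acid-triggered ionisation of the C2–O1 bond of the electron-rich trihydroxyphenyl chroman 12 before ring B is formylated, followed by loss of the C3 proton and re-closure with scrambled configuration; a stalled second formylation is the other risk. The fallback divides the formylation around the deprotection, so that ring B is never both unprotected and unformylated, and sets out from 11. One Vilsmeier–Haack formylation of the tris(benzyloxy)phenyl ring (POCl3, DMF, 0 °C → rt; then H2O) runs through iminium chloride F5 and gives the ring B monoaldehyde F6. Hydrogenolysis (H2, Pd/C, EtOAc) gives the trihydroxy monoaldehyde F7, in which the formyl group already deactivates ring B towards ionisation. A second Vilsmeier–Haack formylation through iminium chloride F8 then gives 14, where the route is rejoined.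

3. Step 4. The process at risk is over-reduction of the two ring A formyl groups (to hydroxymethyl or methyl) or hydrogenolysis of the benzylic C2–O1 bond while the three benzyl ethers are cleaved. The fallback changes the order so that no aldehyde is present at the hydrogenolysis, and sets out from 8. The annulation of step 3 is run with phloroglucinol 1 (4 equiv; catalysed by TRIP of the handedness that delivers (4S)-F2) in place of 3 and should give (2R,3R,4S)-4-isobutyl-3-isopropyl-2-[2,4,6-tris(benzyloxy)phenyl]chroman-5,7-diol F2. Hydrogenolysis (H2, Pd/C, EtOAc) gives the pentaphenol (2R,3R,4S)-4-isobutyl-3-isopropyl-2-(2,4,6-trihydroxyphenyl)chroman-5,7-diol F3. Fourfold Vilsmeier–Haack formylation (POCl3, DMF, 0 °C; then H2O) through tetrakis(iminium) tetrachloride F4 fills the four free ring positions and gives 14, where the route is rejoined.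

## Further compounds

F1 | step 3 | ent-11, (2S,3S,4R)-5,7-dihydroxy-4-isobutyl-3-isopropyl-2-[2,4,6-tris(benzyloxy)phenyl]chroman-6,8-dicarbaldehyde | CC(C)C[C@H]1c2c(O)c(C=O)c(O)c(C=O)c2O[C@H](c2c(OCc3ccccc3)cc(OCc3ccccc3)cc2OCc2ccccc2)[C@H]1C(C)C
F2 | step 4 | (2R,3R,4S)-4-isobutyl-3-isopropyl-2-[2,4,6-tris(benzyloxy)phenyl]chroman-5,7-diol | CC(C)C[C@@H]1c2c(O)cc(O)cc2O[C@@H](c2c(OCc3ccccc3)cc(OCc3ccccc3)cc2OCc2ccccc2)[C@@H]1C(C)C
F3 | step 4 | (2R,3R,4S)-4-isobutyl-3-isopropyl-2-(2,4,6-trihydroxyphenyl)chroman-5,7-diol | CC(C)C[C@@H]1c2c(O)cc(O)cc2O[C@@H](c2c(O)cc(O)cc2O)[C@@H]1C(C)C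
F4 | step 4 | tetrakis(iminium) tetrachloride of F3 (dimethyliminiomethyl groups at C6, C8 and both free positions of ring B) | CC(C)C[C@@H]1c2c(O)c(C=[N+](C)C)c(O)c(C=[N+](C)C)c2O[C@@H](c2c(O)c(C=[N+](C)C)c(O)c(C=[N+](C)C)c2O)[C@@H]1C(C)C.[Cl-].[Cl-].[Cl-].[Cl-]
F5 | step 5 | iminium chloride of 11 (one dimethyliminiomethyl group on ring B) | CC(C)C[C@@H]1c2c(O)c(C=O)c(O)c(C=O)c2O[C@@H](c2c(OCc3ccccc3)cc(OCc3ccccc3)c(C=[N+](C)C)c2OCc2ccccc2)[C@@H]1C(C)C.[Cl-]
F6 | step 5 | (2R,3R,4S)-2-[2,4,6-tris(benzyloxy)-3-formylphenyl]-5,7-dihydroxy-4-isobutyl-3-isopropylchroman-6,8-dicarbaldehyde | CC(C)C[C@@H]1c2c(O)c(C=O)c(O)c(C=O)c2O[C@@H](c2c(OCc3ccccc3)cc(OCc3ccccc3)c(C=O)c2OCc2ccccc2)[C@@H]1C(C)C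
F7 | step 5 | (2R,3R,4S)-2-(3-formyl-2,4,6-trihydroxyphenyl)-5,7-dihydroxy-4-isobutyl-3-isopropylchroman-6,8-dicarbaldehyde | CC(C)C[C@@H]1c2c(O)c(C=O)c(O)c(C=O)c2O[C@@H](c2c(O)cc(O)c(C=O)c2O)[C@@H]1C(C)C
F8 | step 5 | iminium chloride of F7 (dimethyliminiomethyl group at the last free position of ring B) | CC(C)C[C@@H]1c2c(O)c(C=O)c(O)c(C=O)c2O[C@@H](c2c(O)c(C=[N+](C)C)c(O)c(C=O)c2O)[C@@H]1C(C)C.[Cl-]
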